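The tricyclo[5.3.1.0(1,5)]undecane core is read as a dearomatised acylphloroglucinol (ring A: C-1, C-7 to C-11) with one prenyl group on C-1 and a methyl and a prenyl group on C-7. The key step is an oxidative radical cascade on this monocyclic triketone: the C-1 radical, flanked by the C-10 and C-11 carbonyls, closes C-1–C-5 onto the C-7 prenyl, and the tertiary C-4 radical then closes C-3–C-4 onto the C-1 prenyl. Both cyclopentane rings (B and C) and the C-1, C-3 and C-5 stereocentres thus arise from the single C-7 stereocentre, which a catalyst-controlled dearomatising methylation sets. Hydration of the resulting isopropenyl group completes the target.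

Key step: step 4

Remark: locants follow the tricyclo numbering of the target (C-1 is the ring-fusion carbon bonded to C-2, C-5, C-10 and C-11; C-7 is the methyl-bearing bridgehead; ring B = C-1, C-5, C-6, C-7, C-11; ring C = C-1 to C-5) and are also used for the corresponding atoms of 6; enolised tricarbonyl compounds are written as one tautomer.
Assumption: (R)-2-methylbutanoic acid is bought as the single enantiomer.

Step 1
Reactants: 1 (R)-2-methylbutanoic acid; 2 phloroglucinol (benzene-1,3,5-triol)
Product: 4 (2R)-2-methyl-1-(2,4,6-trihydroxyphenyl)butan-1-one, via (2R)-2-methylbutanoyl chloride 3 (not isolated)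
Conditions: 1, (COCl)2, cat. DMF, CH2Cl2, 0 °C to rt, volatiles removed; then 2, AlCl3, CH2Cl2/MeNO2, 0 °C to rt; aq. HCl
Reagents that add atoms: none
Why: Friedel–Crafts acylation of the highly activated triol by the acid chloride made in the flask should stop at mono-acylation because the first acyl group deactivates the ring, and with no base present the α-stereocentre is not enolised.

Step 2
Reactants: 4 (2R)-2-methyl-1-(2,4,6-trihydroxyphenyl)butan-1-one
Product: 5 (2R)-2-methyl-1-[2,4,6-trihydroxy-3,5-bis(3-methylbut-2-en-1-yl)phenyl]butan-1-one
Conditions: prenyl bromide (2.1 equiv), 10% aq. KOH, 0 °C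
Reagents that add atoms: prenyl bromide (1-bromo-3-methylbut-2-ene), CC(C)=CCBr
Why: Twofold C-alkylation of the ambident phenolate in water, where hydrogen bonding shields oxygen, should take place at the two free ring carbons, as in the known preparation of 3,5-diprenylated acylphloroglucinols; the side-chain stereocentre is protected because the phenolate makes the ketone non-enolisable.

Step 3
Reactants: 5 (2R)-2-methyl-1-[2,4,6-trihydroxy-3,5-bis(3-methylbut-2-en-1-yl)phenyl]butan-1-one
Product: 6 (6S)-3,5-dihydroxy-6-methyl-4-[(2R)-2-methylbutanoyl]-2,6-bis(3-methylbut-2-en-1-yl)cyclohexa-2,4-dien-1-one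
Conditions: MeI (1.05 equiv), CsOH·H2O (2.5 equiv), O-allyl-N-(9-anthracenylmethyl)cinchonidinium bromide (10 mol %), PhMe/CH2Cl2, −50 °C
Reagents that add atoms: iodomethane, CI
Why: Proposed new method: the chiral ammonium cation pairs with the acylphloroglucinolate and shields one face of the prenyl-bearing ring carbon, so that MeI, a soft electrophile in a non-polar medium, should alkylate carbon with loss of aromaticity and set C-7 (the two prenyl-bearing carbons are equivalent, so only the face counts, and the cinchoninium pseudo-enantiomer of the catalyst is taken if the opposite sense of induction is found); the closest known reaction types are the NaOMe/MeI dearomatising C-methylation of 3,5-diprenylated acylphloroglucinols and the cinchona phase-transfer asymmetric alkylation of cyclic enolates, including alkylative dearomatisation of this phenol class with Michael acceptors.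

Step 4
Reactants: 6 (6S)-3,5-dihydroxy-6-methyl-4-[(2R)-2-methylbutanoyl]-2,6-bis(3-methylbut-2-en-1-yl)cyclohexa-2,4-dien-1-one
Product: 7 (1S,3R,5S,7S)-8-hydroxy-4,4,7-trimethyl-9-[(2R)-2-methylbutanoyl]-3-(prop-1-en-2-yl)tricyclo[5.3.1.0(1,5)]undec-8-ene-10,11-dione
Conditions: Mn(OAc)3·2H2O (2.2 equiv), Cu(OAc)2·H2O (1.0 equiv), degassed AcOH (0.01 M), rt; chromatography to remove the C-3 epimer
Reagents that add atoms: none
Why: Mn(OAc)3 oxidises the enolised triketone to a radical at the prenyl-bearing ring carbon between two carbonyls (C-1), which adds 5-exo-trig to the prenyl on C-7 to close ring B and form C-1–C-5; the tertiary C-4 radical then adds 5-exo-trig to the prenyl on C-1 to close ring C and form C-3–C-4, and Cu(OAc)2 (returned by Mn(OAc)3) oxidises the terminal tertiary radical with loss of a methyl hydrogen to the isopropenyl group. The closest known reaction type is the Mn(OAc)3/Cu(OAc)2 oxidative radical polycyclisation of unsaturated 1,3-dicarbonyl compounds. C-1 is fixed by C-7, because the tether C-7–C-6–C-5 can reach the planar radical only from the ring face that carries the C-7 prenyl, and C-5 is fixed because only the exo transition state (C-4 syn to the C-11 bridge) keeps the gem-dimethyl radical clear of the enolised C-8 to C-10 bridge and within reach of the C-1 prenyl for a cis ring fusion. C-3 is set in the second closure, where the alkene terminus may lie syn (as in 7) or anti to the C-11 carbonyl; the substrate does not enforce this choice, so the anti-closed C-3 epimer is expected as well and is removed by chromatography. The step also needs site selectivity (bond formation at C-1 leaves the hydrogen-bonded acylated enol intact, whereas reaction at the acyl-bearing C-9 would destroy it and build a congested centre), 5-exo regioselectivity (each attack at the CH end of a trisubstituted alkene gives a tertiary radical) and closure before oxidation (high dilution of Cu(OAc)2).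

Step 5
Reactants: 7 (1S,3R,5S,7S)-8-hydroxy-4,4,7-trimethyl-9-[(2R)-2-methylbutanoyl]-3-(prop-1-en-2-yl)tricyclo[5.3.1.0(1,5)]undec-8-ene-10,11-dione
Product: 9 (1S,3S,5S,7S)-8-hydroxy-3-(2-hydroxypropan-2-yl)-4,4,7-trimethyl-9-[(2R)-2-methylbutanoyl]tricyclo[5.3.1.0(1,5)]undec-8-ene-10,11-dione (target), via tertiary hydroperoxide 8 (not isolated)
Conditions: Co(acac)2 (20 mol %), PhSiH3, O2 (1 atm), THF, rt; then PPh3
Reagents that add atoms: dioxygen, O=O
Why: Mukaiyama hydration: hydrogen-atom transfer from a cobalt hydride to the only isolated alkene should give the tertiary radical (Markovnikov), which captures O2, and PPh3 reduces the hydroperoxide; the tetrasubstituted enol double bond is inert and no stereocentre is created (the C-3 descriptor changes only through priorities).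

Compound list
1 | (R)-2-methylbutanoic acid | CC[C@@H](C)C(=O)O | starting material
2 | phloroglucinol (benzene-1,3,5-triol) | Oc1cc(O)cc(O)c1 | starting material
3 | (2R)-2-methylbutanoyl chloride | CC[C@@H](C)C(Cl)=O | intermediate
4 | (2R)-2-methyl-1-(2,4,6-trihydroxyphenyl)butan-1-one | CC[C@@H](C)C(=O)c1c(O)cc(O)cc1O | intermediate
5 | (2R)-2-methyl-1-[2,4,6-trihydroxy-3,5-bis(3-methylbut-2-en-1-yl)phenyl]butan-1-one | CC[C@@H](C)C(=O)c1c(O)c(CC=C(C)C)c(O)c(CC=C(C)C)c1O | intermediate
6 | (6S)-3,5-dihydroxy-6-methyl-4-[(2R)-2-methylbutanoyl]-2,6-bis(3-methylbut-2-en-1-yl)cyclohexa-2,4-dien-1-one | CC[C@@H](C)C(=O)C1=C(O)[C@](C)(CC=C(C)C)C(=O)C(CC=C(C)C)=C1O | intermediate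
7 | (1S,3R,5S,7S)-8-hydroxy-4,4,7-trimethyl-9-[(2R)-2-methylbutanoyl]-3-(prop-1-en-2-yl)tricyclo[5.3.1.0(1,5)]undec-8-ene-10,11-dione | CC[C@@H](C)C(=O)C1=C(O)[C@]2(C)C[C@H]3C(C)(C)[C@@H](C(C)=C)C[C@@]3(C1=O)C2=O | intermediate
8 | (1S,3S,5S,7S)-3-(2-hydroperoxypropan-2-yl)-8-hydroxy-4,4,7-trimethyl-9-[(2R)-2-methylbutanoyl]tricyclo[5.3.1.0(1,5)]undec-8-ene-10,11-dione | CC[C@@H](C)C(=O)C1=C(O)[C@]2(C)C[C@H]3C(C)(C)[C@@H](C(C)(C)OO)C[C@@]3(C1=O)C2=O | intermediate
9 | (1S,3S,5S,7S)-8-hydroxy-3-(2-hydroxypropan-2-yl)-4,4,7-trimethyl-9-[(2R)-2-methylbutanoyl]tricyclo[5.3.1.0(1,5)]undec-8-ene-10,11-dione | CC[C@@H](C)C(=O)C1=C(O)[C@]2(C)C[C@H]3C(C)(C)[C@@H](C(C)(C)O)C[C@@]3(C1=O)C2=O | target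

Total step count: 5. Longest linear sequence: 5 steps (from 1 or 2 to 9).

Steps most likely to fail

Step 3 (Proposed new method). The chiral ion pair may discriminate the two faces of the prenyl-bearing carbon poorly, and O-methylation or a second C-methylation at the remaining prenyl-bearing carbon may compete. The fallback uses known chemistry and sets out from 5: NaOMe and MeI in MeOH at 0 °C to rt, the established unselective dearomatising C-methylation of this phenol class, should give 6 together with its C-6 epimer, (6R)-3,5-dihydroxy-6-methyl-4-[(2R)-2-methylbutanoyl]-2,6-bis(3-methylbut-2-en-1-yl)cyclohexa-2,4-dien-1-one F1. The two are diastereomers because of the (2R) side chain and would be separated by preparative HPLC on a polysaccharide chiral stationary phase; the fallback comes back to the route at 6.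

Step 4. The mono-cyclised tertiary radical may be oxidised by divalent copper before the second ring closure, and the facial discrimination in that closure is weak at room temperature. The fallback sets out from 6 and replaces the metal oxidants by a halogen-atom-transfer chain. NBS in CH2Cl2 at −78 °C should brominate the prenyl-bearing enol carbon to give (6S)-2-bromo-5-hydroxy-6-methyl-4-[(2R)-2-methylbutanoyl]-2,6-bis(3-methylbut-2-en-1-yl)cyclohex-4-ene-1,3-dione F2 (either configuration at the brominated carbon serves). Et3B/air in CH2Cl2 at −40 °C to rt then starts a bromine-atom-transfer radical cyclisation in which the same two 5-exo closures are followed by bromine transfer to the terminal radical, giving (1S,3S,5S,7S)-3-(2-bromopropan-2-yl)-8-hydroxy-4,4,7-trimethyl-9-[(2R)-2-methylbutanoyl]tricyclo[5.3.1.0(1,5)]undec-8-ene-10,11-dione F3. No oxidant is present to intercept the intermediate radical, and the low temperature should sharpen the choice between the two closure geometries. Silver-assisted hydrolysis of F3 (AgOTf, acetone/H2O) should give the carbinol directly, so the fallback comes back to the route at 9 and step 5 is not needed.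

Step 2. O-prenylation, over-alkylation to dearomatised triprenyl material and cyclisation of a prenyl group onto a neighbouring hydroxyl may erode the double C-alkylation in aqueous base. The fallback sets out from 4 and changes the mode of alkylation to a Lewis-acid Friedel–Crafts prenylation with 2-methylbut-3-en-2-ol and BF3·OEt2 in dioxane at rt (short reaction time), which alkylates carbon only and cannot dearomatise; it comes back to the route at 5, and no compound outside the list is made (F0).

Further compounds
F1 | step 3 | (6R)-3,5-dihydroxy-6-methyl-4-[(2R)-2-methylbutanoyl]-2,6-bis(3-methylbut-2-en-1-yl)cyclohexa-2,4-dien-1-one | CC[C@@H](C)C(=O)C1=C(O)[C@@](C)(CC=C(C)C)C(=O)C(CC=C(C)C)=C1O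
F2 | step 4 | (6S)-2-bromo-5-hydroxy-6-methyl-4-[(2R)-2-methylbutanoyl]-2,6-bis(3-methylbut-2-en-1-yl)cyclohex-4-ene-1,3-dione | CC[C@@H](C)C(=O)C1=C(O)[C@](C)(CC=C(C)C)C(=O)C(Br)(CC=C(C)C)C1=O
F3 | step 4 | (1S,3S,5S,7S)-3-(2-bromopropan-2-yl)-8-hydroxy-4,4,7-trimethyl-9-[(2R)-2-methylbutanoyl]tricyclo[5.3.1.0(1,5)]undec-8-ene-10,11-dione | CC[C@@H](C)C(=O)C1=C(O)[C@]2(C)C[C@H]3C(C)(C)[C@@H](C(C)(C)Br)C[C@@]3(C1=O)C2=O
F0 | step 2 | none | none
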